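**Strategy.** The depside is cut at its central ester carbon. This carbon sits alone between C1' of ring A (flanked by C2'-OMe and C6'-Me) and O4 of ring B (flanked by C3-Me and C5-Me), so it is supplied as carbon monoxide. One palladium-catalysed aryloxycarbonylation forms both C1'–C(=O) and C(=O)–O4 from three components. Ring A is therefore carried as a hexasubstituted iodide (I at C1', Cl at C5', MOM ether at O4'). Ring B is carried as a phenol with a single free OH. Each partner is made in four steps from a β-orcinol building block, and one mild acid step frees O4'–H.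

Key step: step 9

**Remarks on the chemistry**
- Locants: ring A (acyl ring) carries primed numbers, C1' being the future carbonyl-bearing carbon. Ring B has C1 at CO2Me. These locants are used for all precursors.
- In iodide 5 the ring order is Cl, Me, I, OMe, Me, OMOM, so iodine is meta to chlorine and para to the MOM ether. The systematic name is therefore 1-chloro-3-iodo-4-methoxy-6-(methoxymethoxy)-2,5-dimethylbenzene. A 1-chloro-4-iodo-5-methoxy locant set would put iodine para to chlorine and lead to the wrong depside.
- Chlorine is installed before iodine, for two reasons: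
  - C5' is the intrinsically favoured site (ortho to OH, para to OMe). The only C–H left for iodination is then C1'.
  - No chlorinating agent ever meets an electron-rich aryl iodide, so iodine oxidation and ipso exchange are avoided.
- Assumption: compounds 1, 6 and 12 are purchased.

**Ring A iodide**

Step 1
Reactants: 1 2,5-dimethylresorcinol
Product: 2 3-methoxy-2,5-dimethylphenol
Conditions: MeI (0.9 equiv), K2CO3 (1.0 equiv), acetone, reflux
Reagents that add atoms: iodomethane, CI
Why: In this Williamson ether synthesis on a symmetric diol either oxygen gives the same monoether, a deficit of MeI holds back the diether, and unreacted 1 and the neutral diether are easily separated and recycled.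

Step 2
Reactants: 2 3-methoxy-2,5-dimethylphenol
Product: 3 2-chloro-5-methoxy-3,6-dimethylphenol
Conditions: SO2Cl2 (1.0 equiv), 2,2,6,6-tetramethylpiperidine (10 mol %), toluene, 0 °C to rt, dark
Reagents that add atoms: sulfuryl chloride, O=S(=O)(Cl)Cl
Why: In this amine-catalysed ortho-selective electrophilic chlorination of a phenol, the N-chloroamine formed in the flask is hydrogen-bonded to O4'–H and delivers chlorine to the adjacent C5', which is also para to C2'-OMe and less shielded than C1', toward which the O-methyl group is turned by the C3' methyl.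

Step 3
Reactants: 3 2-chloro-5-methoxy-3,6-dimethylphenol
Product: 4 2-chloro-4-iodo-5-methoxy-3,6-dimethylphenol
Conditions: NIS (1.05 equiv), TsOH·H2O (10 mol %), MeCN, 0 °C to rt, dark
Reagents that add atoms: N-iodosuccinimide, O=C1CCC(=O)N1I
Why: Electrophilic aromatic iodination with acid-activated NIS has only one ring C–H to attack (C1', para to the free OH and ortho to OMe), so regiochemistry is not in question and C–Cl and the methyl groups are inert under ionic conditions.

Step 4
Reactants: 4 2-chloro-4-iodo-5-methoxy-3,6-dimethylphenol
Product: 5 1-chloro-3-iodo-4-methoxy-6-(methoxymethoxy)-2,5-dimethylbenzene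
Conditions: MOMCl (1.5 equiv), i-Pr2NEt (2 equiv), CH2Cl2, 0 °C to rt
Reagents that add atoms: chloromethyl methyl ether, COCCl
Why: MOM protection (O-alkylation through the small, very reactive oxocarbenium ion of MOMCl) copes with the Cl/Me-flanked but acidic phenol and leaves both carbon–halogen bonds untouched.

**Ring B phenol**

Step 5
Reactants: 6 methyl 2,4-dihydroxy-3,6-dimethylbenzoate (methyl atratate)
Product: 7 methyl 5-formyl-2,4-dihydroxy-3,6-dimethylbenzoate
Conditions: Cl2CHOMe (1.5 equiv), TiCl4 (3 equiv), CH2Cl2, −10 °C to rt; then 1 M aq. HCl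
Reagents that add atoms: dichloromethyl methyl ether, COC(Cl)Cl; water, O
Why: In this Rieche formylation the titanium phenoxide guides the chloro(methoxy)carbenium electrophile to C5, the only open ring position (ortho to 4-OH, para to 2-OH), and aqueous work-up hydrolyses the α-chloro ether to the aldehyde.

Step 6
Reactants: 7 methyl 5-formyl-2,4-dihydroxy-3,6-dimethylbenzoate
Product: 8 methyl 2,4-dihydroxy-3,5,6-trimethylbenzoate
Conditions: Et3SiH (3 equiv), TFA, CH2Cl2, 0 °C to rt
Reagents that add atoms: none
Why: In this ionic hydrogenation the protonated aldehyde and then the benzylic cation, stabilised by the ortho and para hydroxyl groups, each take hydride from the silane, while the ester and the ring stay intact.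

Step 7
Reactants: 8 methyl 2,4-dihydroxy-3,5,6-trimethylbenzoate
Product: 10 methyl 4-(benzyloxy)-2-methoxy-3,5,6-trimethylbenzoate, via 4-O-benzyl ether 9 (not isolated)
Conditions: BnBr (1.0 equiv), K2CO3 (1.2 equiv), DMF, rt; then MeI (3 equiv), K2CO3 (2 equiv), 50 °C, same flask
Reagents that add atoms: benzyl bromide, BrCc1ccccc1; iodomethane, CI
Why: In this sequential Williamson alkylation the 2-OH is locked in a hydrogen bond to the ester carbonyl, so one equivalent of BnBr takes the free 4-OH first, and the chelated 2-OH is then methylated by excess MeI on warming.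

Step 8
Reactants: 10 methyl 4-(benzyloxy)-2-methoxy-3,5,6-trimethylbenzoate
Product: 11 methyl 4-hydroxy-2-methoxy-3,5,6-trimethylbenzoate
Conditions: H2 (1 atm), 10% Pd/C, EtOAc/MeOH, rt
Reagents that add atoms: none
Why: Catalytic hydrogenolysis of a benzyl aryl ether is clean here because ring B carries no halogen or other reducible group at this stage.

**Union and end game**

Step 9
Reactants: 5 1-chloro-3-iodo-4-methoxy-6-(methoxymethoxy)-2,5-dimethylbenzene; 11 methyl 4-hydroxy-2-methoxy-3,5,6-trimethylbenzoate; 12 carbon monoxide
Product: 15 3-methoxy-4-(methoxycarbonyl)-2,5,6-trimethylphenyl 3-chloro-6-methoxy-4-(methoxymethoxy)-2,5-dimethylbenzoate (4'-O-MOM depside), via aroyl chloride 13 (not isolated), via N-aroylpyridinium chloride 14 (not isolated)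
Conditions: Pd(P(t-Bu)3)2 (5 mol %), Bu4NCl (1.2 equiv), CO (10 atm), i-Pr2NEt (2.5 equiv), DMAP (20 mol %), toluene, 100 °C, autoclave
Reagents that add atoms: carbon monoxide (12), [C-]#[O+]; tetrabutylammonium chloride, CCCC[N+](CCCC)(CCCC)CCCC.[Cl-] (acyl chlorine of 13 only); DMAP, CN(C)c1ccncc1 (pyridinium unit of 14 only)
Why: Monoligated zerovalent palladium released from Pd(P(t-Bu)3)2 adds oxidatively to the C1'–I bond of 5, CO inserts to give the aroyl palladium halide (easing the crowding between the metal and the C2'-OMe/C6'-Me pair), and after iodide-for-chloride exchange the bulky phosphine and bound CO force reductive elimination of aroyl chloride 13. DMAP turns 13 into the acylpyridinium salt 14, whose acyl group is taken by O4 of the ammonium phenoxide of 11, so the slow union of two doubly ortho-flanked partners happens off the metal through a slim, acylium-like electrophile that the C2'-OMe and O4'-MOM donors stabilise. The closest known reaction type is the palladium-catalysed aryloxycarbonylation of aryl iodides in its variant with in situ acid chloride formation, which suits weak and hindered nucleophiles. Two skeletal bonds, C1'–C(=O) and C(=O)–O4, are made, no ring is closed and no stereocentre arises. Iodide-over-chloride selectivity rests on the much weaker C–I bond, on the C5'–Cl bond being buried between C6'-Me and O4'-MOM on an electron-rich ring, and on CO lowering the electron density at palladium, while carbonylation beats direct diaryl ether formation because CO under pressure intercepts the aryl palladium species before the hindered phenoxide could bind. Both rings are fully substituted, 11 offers a single OH and O4' is masked, so C–H palladation, C-acylation and self-condensation have no site.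

Step 10
Reactants: 15 4'-O-MOM depside
Product: 16 3-methoxy-4-(methoxycarbonyl)-2,5,6-trimethylphenyl 3-chloro-4-hydroxy-6-methoxy-2,5-dimethylbenzoate (CNP0192286.0)
Conditions: HCl (1.25 M in MeOH), CH2Cl2, rt to 40 °C
Reagents that add atoms: none
Why: Acid-catalysed acetal exchange (MOM cleavage) passes the CH2 unit to methanol, both ester carbonyls are shielded from addition by two ortho substituents each, and any exchange at the methyl ester in methanol is degenerate.

**Compound list**
1 | 2,5-dimethylresorcinol (2,5-dimethylbenzene-1,3-diol) | Cc1cc(O)c(C)c(O)c1 | starting material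
2 | 3-methoxy-2,5-dimethylphenol | COc1cc(C)cc(O)c1C | intermediate
3 | 2-chloro-5-methoxy-3,6-dimethylphenol | COc1cc(C)c(Cl)c(O)c1C | intermediate
4 | 2-chloro-4-iodo-5-methoxy-3,6-dimethylphenol | COc1c(I)c(C)c(Cl)c(O)c1C | intermediate
5 | 1-chloro-3-iodo-4-methoxy-6-(methoxymethoxy)-2,5-dimethylbenzene | COCOc1c(Cl)c(C)c(I)c(OC)c1C | intermediate
6 | methyl 2,4-dihydroxy-3,6-dimethylbenzoate (methyl atratate) | COC(=O)c1c(C)cc(O)c(C)c1O | starting material
7 | methyl 5-formyl-2,4-dihydroxy-3,6-dimethylbenzoate | COC(=O)c1c(C)c(C=O)c(O)c(C)c1O | intermediate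
8 | methyl 2,4-dihydroxy-3,5,6-trimethylbenzoate | COC(=O)c1c(C)c(C)c(O)c(C)c1O | intermediate
9 | methyl 4-(benzyloxy)-2-hydroxy-3,5,6-trimethylbenzoate | COC(=O)c1c(C)c(C)c(OCc2ccccc2)c(C)c1O | intermediate
10 | methyl 4-(benzyloxy)-2-methoxy-3,5,6-trimethylbenzoate | COC(=O)c1c(C)c(C)c(OCc2ccccc2)c(C)c1OC | intermediate
11 | methyl 4-hydroxy-2-methoxy-3,5,6-trimethylbenzoate | COC(=O)c1c(C)c(C)c(O)c(C)c1OC | intermediate
12 | carbon monoxide | [C-]#[O+] | starting material
13 | 3-chloro-6-methoxy-4-(methoxymethoxy)-2,5-dimethylbenzoyl chloride | COCOc1c(Cl)c(C)c(C(Cl)=O)c(OC)c1C | intermediate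
14 | 1-[3-chloro-6-methoxy-4-(methoxymethoxy)-2,5-dimethylbenzoyl]-4-(dimethylamino)pyridinium chloride | COCOc1c(Cl)c(C)c(C(=O)[n+]2ccc(N(C)C)cc2)c(OC)c1C.[Cl-] | intermediate
15 | 3-methoxy-4-(methoxycarbonyl)-2,5,6-trimethylphenyl 3-chloro-6-methoxy-4-(methoxymethoxy)-2,5-dimethylbenzoate | COC(=O)c1c(C)c(C)c(OC(=O)c2c(C)c(Cl)c(OCOC)c(C)c2OC)c(C)c1OC | intermediate
16 | 3-methoxy-4-(methoxycarbonyl)-2,5,6-trimethylphenyl 3-chloro-4-hydroxy-6-methoxy-2,5-dimethylbenzoate | COC(=O)c1c(C)c(C)c(OC(=O)c2c(C)c(Cl)c(O)c(C)c2OC)c(C)c1OC | target

**Step count.** Total: 10 steps. Longest linear sequence: 6 steps (steps 1–4, 9, 10; the ring B arm, steps 5–8, 9, 10, is equally long).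

**Steps most likely to fail**

1. **Step 9.**
   - Risk: Oxidative addition and CO insertion at the doubly flanked C1' may be slow. That would let hydrodeiodination or late insertion into C–Cl compete. Acyl transfer to the doubly flanked phenoxide may also stall.
   - Fallback: it sets out from 5 and returns to the route at 15.
   - Iodine–magnesium exchange of 5 with i-PrMgCl·LiCl (THF, −20 °C) should give [3-chloro-6-methoxy-4-(methoxymethoxy)-2,5-dimethylphenyl]magnesium chloride F1.
   - Quenching with CO2 then gives 3-chloro-6-methoxy-4-(methoxymethoxy)-2,5-dimethylbenzoic acid F2.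
   - Neutral activation with 1-chloro-N,N,2-trimethylprop-1-en-1-amine (CH2Cl2, 0 °C) spares the MOM ether and provides 13 as a discrete reagent.
   - Heating 13 with 11, Et3N and DMAP in toluene reaches 15 by classical stoichiometric esterification.

2. **Step 2.**
   - Risk: Site selectivity between C5' and C1' may be poor, and a second chlorination may follow.
   - Fallback: it sets out from 2 and returns at 3.
   - Acetylation (Ac2O, pyridine) gives 3-methoxy-2,5-dimethylphenyl acetate F3.
   - With the phenol oxygen reduced to a weak donor, the C2'-OMe group alone steers SO2Cl2 (CH2Cl2, 0 °C) to its para position C5'. This gives 2-chloro-5-methoxy-3,6-dimethylphenyl acetate F4.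
   - K2CO3 in MeOH removes the acetyl group and delivers 3.

3. **Step 1.**
   - Risk: Over-alkylation of the symmetric diol is statistical, so part of the material ends up as diether and part stays as unreacted diol.
   - Fallback: it sets out from 1 and returns at 2.
   - Exhaustive methylation (excess MeI, K2CO3, DMF) gives 1,3-dimethoxy-2,5-dimethylbenzene F5.
   - NaSEt in DMF at 120 °C cleaves one methyl ether by SN2 attack at the methyl carbon. The cleavage stops there because the resulting phenoxide deactivates the second ether.
   - Acid work-up gives 2.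

**Further compounds**
F1 | step 9 | [3-chloro-6-methoxy-4-(methoxymethoxy)-2,5-dimethylphenyl]magnesium chloride | COCOc1c(Cl)c(C)c([Mg]Cl)c(OC)c1C
F2 | step 9 | 3-chloro-6-methoxy-4-(methoxymethoxy)-2,5-dimethylbenzoic acid | COCOc1c(Cl)c(C)c(C(O)=O)c(OC)c1C
F3 | step 2 | 3-methoxy-2,5-dimethylphenyl acetate | CC(=O)Oc1cc(C)cc(OC)c1C
F4 | step 2 | 2-chloro-5-methoxy-3,6-dimethylphenyl acetate | CC(=O)Oc1c(Cl)c(C)cc(OC)c1C
F5 | step 1 | 1,3-dimethoxy-2,5-dimethylbenzene | COc1cc(C)cc(OC)c1C
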